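Time is the first thing to read in the earlier runs: in both, the rate of bis adduct formation falls within 2.50 h.

common to all: solid substrate 0.062 M
- north-east: partner 0.65 equiv; run made earlier
- south: partner 3.6 equiv; run made earlier
- noon: partner 0.500 equiv; time 5.0 h
- midnight: partner 1.50 equiv; time 5.0 h
- dusk: partner 2.50 equiv; time 5.0 h

| run | time / h | bis adduct / % | first product / % |
|---|---|---|---|
| north-east | 0.167 | 0 | 0 |
| north-east | 0.500 | 1.5 | 0.1 |
| north-east | 0.833 | 2.7 | 0.7 |
| north-east | 1.33 | 3.9 | 0.4 |
| north-east | 2.00 | 4.6 | 1.0 |
| north-east | 2.50 | 4.7 | 1.3 |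
| south | 0.417 | 3.1 | 0 |
| south | 0.833 | 7.1 | 0.5 |
| south | 1.33 | 8.8 | 0 |
| south | 1.50 | 9.1 | 0.7 |
| south | 2.00 | 10.3 | 1.2 |
| south | 2.50 | 10.9 | 0.7 |

(each reading ± 0.5 percentage points)

* final bis adduct, as a percentage of the solid substrate charged, for each flask in turn (noon, midnight, dusk)

The north-east run rises by 0.8 percentage points from 1.33 h to 2.50 h, on readings that scatter by 0.5 points, so the factor of the fall is read in the south run. There the mean rate up to 0.833 h, divided by the mean rate from 1.33 h to 2.50 h, reads:

south: fall = 4.75

The bis adduct's own use of partner gives no such factor. In the south run it has taken 6.06 % of the charged partner at two per adduct, a slowing of 1.06. The centres of the two time windows stand 1.50 h apart, so: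

τ = gap / ln(fall) = 0.962 h

This is the fading time, in which the rate sinks by the factor e. A rate fading so leaves the share exp(−t/τ) of its total still to come:

at 2.50 h: 7.43 %
at 5.0 h: 0.553 %

Assuming this south reading for both runs, the plateaus read 5.08 % for north-east and 11.8 % for south. Proportion to partner, the zero of the scale, would multiply the plateau by 5.54, but it grows by 2.32, a power of 0.491. This reckoning gives 4.46 %, 7.66 % and 9.84 %.

The forecast, which suspects “perhaps partner loss or solid passivation”, says 4.5 %, 8.3 % and 10.5 %, higher than this reckoning at midnight and dusk.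

The flasks give 3.44 %, 7.74 % and 10.1 %, so the forecast held, with noon 1.1 points below it.

    starting material + partner → first product (k = 0.0640 M⁻¹ s⁻¹)
    partner + first product → bis adduct (k = 0.190 M⁻¹ s⁻¹)
    starting material ⇌ dormant form (K = 0.390, k = 0.00190 s⁻¹)
    partner → decomposed reagent (k = 5.30 × 10⁻⁴ s⁻¹)
    solid substrate ⇌ starting material, rate k5*(cs5 - [starting material]) while solid is left; crystals form when [starting material] > cs5 (solubility = 9.00 mM, k = 1.80 × 10⁻⁴ s⁻¹)

In midnight, partner has a half-life of 0.36 h by decomposition alone, and it stands at 0 % at 5.00 h. The 5.0 h of the flasks spans 5.20 fading times of 0.962 h as read in the south run, and a run ten times as long changes midnight's bis adduct by nothing. Dusk holds 10.1 % bis adduct at 5.00 h and 10.1 % at 50.0 h.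

(The numbers in the tables stem from a simulated flask from invented constants; the scatter is artificial.)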